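## Assumptions
- Genipin (1) is taken as a commercial chiral-pool starting material (C5 and C9 are 4aS,7aS, identical to the target's C5/C9). Its C1 hemiacetal is an anomeric mixture, so C1 is left unspecified until the last ring closure.
- The target's (E)-arylidene geometry is kept as written in the SMILES.

## Retrosynthetic overview
1. Target ← phenol acetylation ← (E)-aldol condensation of a 4-silyloxybenzaldehyde onto the α-CH2 of a cis-fused THF/γ-lactone tetracycle.
2. That tetracycle ← acid-promoted cascade of a β,γ-dihydroxy ester (C1-OMe acetal): C10-OH transacetalizes at C1 to close the THF ring, and C8-OH lactonizes. C1 is forced by the ring system.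
3. The C10 stereocentre comes from a chelation-controlled Reformatsky addition to an α-hydroxy aldehyde.
4. The C8 quaternary carbinol with the C6=C7 alkene comes from genipin's C7=C8 alkene by convex-face epoxidation, selenide opening and selenoxide elimination.
5. Ring order: the pyran and cyclopentene are already present in genipin, then the THF acetal and lactone are formed together. The bold step is the chelation-controlled Reformatsky addition feeding the one-pot double cyclization.

## Route

**Step 1**
Reactants: 1 genipin
Product: 2, methyl 1-methoxy-10-hydroxy analogue (1-O-methylgenipin, C1 epimeric mixture)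
Conditions: MeOH, Amberlyst-15 (H⁺), rt
Reagents that add atoms: methanol, CO (OMe retained)
Why: Acid-catalysed hemiacetal → methyl acetal exchange (Fischer glycosidation) masks the lactol, so it survives the later oxidation and base steps. The C1 mixture is harmless because C1 is re-ionised at the end.

**Step 2**
Reactants: 2
Product: 3, 7β,8β-epoxide of 2
Conditions: mCPBA, NaHCO3, CH2Cl2, 0 °C
Reagents that add atoms: mCPBA, O=C(OO)c1cccc(Cl)c1 (transfers O)
Why: Prilezhaev epoxidation of the electron-rich trisubstituted C7=C8 alkene. It occurs from the convex β-face, the face of H5/H9, because the pyran ring hangs on the α-face. This places the future C8–O on the β-face as in the target. The push-pull C3=C4 enoate is inert.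

**Step 3**
Reactants: 3
Product: 4, 7α-phenylselanyl-8β-hydroxy compound
Conditions: PhSeSePh, NaBH4, MeOH, 0 °C → rt
Reagents that add atoms: diphenyl diselenide, c1ccccc1[Se][Se]c1ccccc1 (PhSe retained)
Why: Sharpless–Reich epoxide opening. PhSe⁻ attacks the secondary C7 trans (from the α-face) and leaves the tertiary C8 alkoxide with its configuration intact.

**Step 4**
Reactants: 4
Product: 5, diol with C8β-OH, C10-CH2OH and C6=C7 alkene
Conditions: 30% H2O2, pyridine, CH2Cl2, 0 °C → rt
Reagents that add atoms: none (Se leaves as PhSeOH)
Why: Selenoxide syn-elimination uses the syn C6-Hα. C8 has no H, so the alkene forms only toward C6. The result is the 1,2-transposed tertiary allylic alcohol with C8-O β, and no new stereocentre is created.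

**Step 5**
Reactants: 5
Product: 6, α-hydroxy aldehyde (C10 = CHO)
Conditions: SO3·py, DMSO, Et3N, CH2Cl2, 0 °C
Reagents that add atoms: none
Why: Parikh–Doering oxidation is basic and selective for the primary carbinol. The tertiary C8-OH is untouched, and C8 cannot enolise or epimerise. Basic conditions also avoid a premature C10-OH/C1-OMe bridging acetal.

**Step 6**
Reactants: 6 + 7 ethyl bromoacetate
Product: 8, β,γ-dihydroxy ethyl ester (C10-OH, C8-OH, 1-OMe)
Conditions: Zn (TMSCl-activated), THF, 0 °C → rt
Reagents that add atoms: ethyl bromoacetate, BrCC(=O)OCC (incorporated as reactant 7)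
Why: Reformatsky reaction under Cram-chelate control. The Zn chelate of the C8-O/C10=O attacks from the C7 face, away from the C1-bearing C9 face. This puts O10 toward C9 and C11 syn to O8, which is the cis-fused THF/lactone configuration of the target (C10 stereocentre set here).

**Step 7**
Reactants: 8
Product: 9, tetracyclic THF-acetal γ-lactone (C11H2)
Conditions: TsOH·H2O (20 mol %), PhMe, 4 Å MS, 70 °C
Reagents that add atoms: none (MeOH and EtOH are lost)
Why: Double cyclization. Ionisation at C1 (oxocarbenium) is trapped by the cis C10-OH in a transacetalization, which closes the THF ring. The C1 configuration is forced by the two α-face rings. The tertiary C8-OH then lactonizes onto the ester to give the 5-membered cis-fused lactone.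

**Step 8**
Reactants: 9 + 10 (4-TBSO-benzaldehyde)
Product: 11, β-hydroxy-α-(silyloxybenzyl) lactone (aldol adduct, C11/C12 mixture)
Conditions: LDA (1.05 equiv), THF, −78 °C; then 10, −78 °C
Reagents that add atoms: 4-(tert-butyldimethylsilyloxy)benzaldehyde, O=Cc1ccc(O[Si](C)(C)C(C)(C)C)cc1 (incorporated as reactant 10)
Why: Lactone enolate aldol. Low temperature prevents E1cB loss of the β-alkoxy C10–O. The TBS group protects the phenol from the enolate.

**Step 9**
Reactants: 11
Product: 12, (E)-arylidene lactone TBS ether
Conditions: MsCl, Et3N, CH2Cl2, 0 °C; then DBU, rt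
Reagents that add atoms: none
Why: Mesylation followed by E1cB elimination under thermodynamic control gives the (E)-α-arylidene lactone (aryl trans to C=O), the configuration in the target. Any Z isomer is removed by chromatography.

**Step 10**
Reactants: 12
Product: 13, 3-O-acetylprismatomerin
Conditions: TBAF, AcOH, THF, 0 °C; then Ac2O, Et3N, DMAP, CH2Cl2
Reagents that add atoms: acetic anhydride, CC(=O)OC(C)=O (acetyl retained)
Why: Buffered fluoride removes the aryl silyl ether and the phenoxide is acetylated in the same pot. AcOH prevents lactone opening and Michael addition. No stereocentre is touched.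

## Compound list
1 | genipin, methyl (4aS,7aS)-1-hydroxy-7-(hydroxymethyl)-1,4a,5,7a-tetrahydrocyclopenta[c]pyran-4-carboxylate | COC(=O)C1=COC(O)[C@@H]2C(CO)=CC[C@H]12 | starting material
2 | 1-O-methylgenipin | COC(=O)C1=COC(OC)[C@@H]2C(CO)=CC[C@H]12 | intermediate
3 | 7β,8β-epoxy-1-methoxy-10-hydroxy compound | COC(=O)C1=COC(OC)[C@@H]2[C@@]3(CO)O[C@H]3C[C@H]12 | intermediate
4 | 7α-phenylselanyl-8β-hydroxy-10-hydroxy compound | COC(=O)C1=COC(OC)[C@@H]2[C@](O)(CO)[C@H]([Se]c3ccccc3)C[C@H]12 | intermediate
5 | 8β,10-dihydroxy-Δ6 compound | COC(=O)C1=COC(OC)[C@@H]2[C@](O)(CO)C=C[C@H]12 | intermediate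
6 | 8β-hydroxy-10-al | COC(=O)C1=COC(OC)[C@@H]2[C@](O)(C=O)C=C[C@H]12 | intermediate
7 | ethyl bromoacetate | BrCC(=O)OCC | starting material
8 | β,γ-dihydroxy ethyl ester | COC(=O)C1=COC(OC)[C@@H]2[C@](O)([C@@H](O)CC(=O)OCC)C=C[C@H]12 | intermediate
9 | tetracyclic THF-acetal lactone | COC(=O)C1=CO[C@@H]2O[C@H]3CC(=O)O[C@]34C=C[C@H]1[C@H]24 | intermediate
10 | 4-(tert-butyldimethylsilyloxy)benzaldehyde | O=Cc1ccc(O[Si](C)(C)C(C)(C)C)cc1 | starting material
11 | aldol adduct (C11/C12 unspecified) | COC(=O)C1=CO[C@@H]2O[C@H]3C(C(O)c4ccc(O[Si](C)(C)C(C)(C)C)cc4)C(=O)O[C@]34C=C[C@H]1[C@H]24 | intermediate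
12 | (E)-arylidene lactone, TBS ether | COC(=O)C1=CO[C@@H]2O[C@H]3/C(=C\c4ccc(O[Si](C)(C)C(C)(C)C)cc4)C(=O)O[C@]34C=C[C@H]1[C@H]24 | intermediate
13 | 3-O-acetylprismatomerin | COC(=O)C1=CO[C@@H]2O[C@H]3/C(=C\c4ccc(OC(C)=O)cc4)C(=O)O[C@]34C=C[C@H]1[C@H]24 | target

## Checks
- C5/C9 come from genipin and are never touched. C8 is set by the convex-face epoxide, which is retained through the selenide opening and elimination. C10 is set by the chelation-controlled Reformatsky addition. C1 is forced by the two α-face rings in step 7. The (E)-alkene forms in step 9.
- Rings in the target: cyclopentene, dihydropyran, THF acetal (C1–O–C10–C8–C9) and α-arylidene γ-lactone (C8–O–C13–C11–C10). All are present in 13.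
- Atom bookkeeping: 8 (C16) loses MeOH and EtOH to give 9 (C13); 9 plus C9 (CH-aryl unit: CH + C6 ring + OAc) gives 13 (C22).

## Totals
Total steps: 10. Longest linear sequence: 10 steps (from genipin).

## Three steps most likely to fail
1. **Step 6, C10 diastereoselectivity.** The chelation model could give the wrong C10 epimer, which cannot close the cis-fused THF/lactone. Fallback: acylate the C8-OH of 6 with bromoacetyl bromide and run an intramolecular SmI2 Reformatsky–aldol. A cyclic samarium chelate then forms the lactone and the C10 stereocentre directly.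
2. **Step 3, selenolate chemoselectivity.** PhSe⁻ could add in conjugate fashion to the β-alkoxyacrylate instead of opening the hindered epoxide. Fallback: skip steps 2–4 and run a Schenck singlet-oxygen ene reaction on 2 (O2, TPP, hν, then PPh3), with β-face attack and C6–H abstraction, to reach diol 5 directly.
3. **Step 7, acid cascade.** The C1 oxocarbenium is poorly stabilised, so the cascade may stall or give side products. Fallback: hydrolyse the C1-OMe of 8 to the lactol (aq. TFA), lactonize with DBU, then close the bridged acetal by glycosyl-type activation of the lactol (Tf2O, 2,6-di-tert-butylpyridine) in place of Brønsted acid.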